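**Assumption:** Ardisiphenol D has no stereocentres (the SMILES contains none), so there is no enantiomer to control. The tridecyl chain is linear n-C13H27.

## Retrosynthetic overview
1. Target 8 is a hydroquinone monoacetate. The C–OAc bond is disconnected first, and this is the proposed new step: para-selective oxidative C–H acetoxylation of phenol 6 puts oxygen para to the OH, between the OMe and the alkyl chain.
2. Phenol 6 comes from statistical mono-O-demethylation of the symmetrical ether 5.
3. Ether 5 comes from Kumada coupling of commercial 1-bromo-3,5-dimethoxybenzene (4) with tridecylMgBr (3), which is made from 1-bromotridecane (1) and Mg (2).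
4. The aromatic ring is commercial, so no ring is formed in the route.

## Route

**Step 1**
Reactants: 1 (1-bromotridecane), 2 (magnesium turnings)
Product: 3 (tridecylmagnesium bromide)
Conditions: Mg (1.3 equiv), I2 (cat.), THF, 40 °C → rt, 2 h
Reagents that add atoms: Mg, [Mg] (becomes MgBr in 3)
Why: Oxidative insertion of Mg into the primary C–Br bond (Grignard formation) gives the alkyl nucleophile for Step 2.

**Step 2**
Reactants: 3 (tridecylmagnesium bromide), 4 (1-bromo-3,5-dimethoxybenzene)
Product: 5 (1,3-dimethoxy-5-tridecylbenzene)
Conditions: Ni(dppp)Cl2 (3 mol%), THF, 0 °C → rt, 12 h; aq. NH4Cl workup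
Reagents that add atoms: none (the Grignard is the listed reactant)
Why: Kumada–Corriu C(sp2)–C(sp3) coupling installs the C13 chain; the bidentate dppp ligand suppresses β-hydride chain-walking of the primary alkyl group.

**Step 3**
Reactants: 5 (1,3-dimethoxy-5-tridecylbenzene)
Product: 6 (3-methoxy-5-tridecylphenol)
Conditions: BBr3 (0.7 equiv), CH2Cl2, –78 → 0 °C, 3 h; MeOH quench; recover and recycle unreacted 5
Reagents that add atoms: none (boron and the methyl group are lost)
Why: BBr3 ether cleavage of a symmetrical bis-ether needs no regiocontrol, and sub-stoichiometric BBr3 limits over-demethylation to the resorcinol (statistical mono-demethylation).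

**Step 4**
Reactants: 6 (3-methoxy-5-tridecylphenol), 7 (phenyliodine(III) diacetate, PIDA)
Product: 8 (Ardisiphenol D, 4-hydroxy-2-methoxy-6-tridecylphenyl acetate)
Conditions: PhI(OAc)2 (0.95 equiv), HFIP, 0 °C, 1 h; aq. Na2S2O3 quench
Reagents that add atoms: PIDA, CC(=O)OI(OC(C)=O)c1ccccc1 (supplies the acetoxy group that ends up on the ring)
Why: Proposed new method: the phenol exchanges onto I(III) to give ArO–I(Ph)OAc, which ionises in HFIP to a phenoxenium-type ion, with positive charge only at the H-bearing carbons ortho and para to O because both ring substituents are meta to the OH; acetate released from PIDA adds at the para carbon, and the 4-acetoxycyclohexadienone loses H+ to re-aromatise directly to the 4-acetoxyphenol unit (net: ArH + PhI(OAc)2 gives ArOAc + PhI + AcOH, so PIDA supplies all the acetate), with the para-quinoid adduct favoured over the ortho one and sub-stoichiometric oxidant at 0 °C limiting quinone formation; the closest known chemistry is Kita-type PIFA/PIDA oxidative nucleophilic substitution of phenols and phenol ethers and Fremy-type para-oxygenation of 3,5-disubstituted phenols, but direct para-C–H acetoxylation of a free phenol to a hydroquinone monoacetate is the new element, and no stereocentre is formed.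

## Compound list
1 | 1-bromotridecane | CCCCCCCCCCCCCBr | starting material
2 | magnesium | [Mg] | starting material
3 | tridecylmagnesium bromide | CCCCCCCCCCCCC[Mg]Br | intermediate
4 | 1-bromo-3,5-dimethoxybenzene | COc1cc(Br)cc(OC)c1 | starting material
5 | 1,3-dimethoxy-5-tridecylbenzene | CCCCCCCCCCCCCc1cc(OC)cc(OC)c1 | intermediate
6 | 3-methoxy-5-tridecylphenol | CCCCCCCCCCCCCc1cc(O)cc(OC)c1 | intermediate
7 | phenyliodine(III) diacetate (PIDA) | CC(=O)OI(OC(C)=O)c1ccccc1 | starting material (reagent)
8 | Ardisiphenol D (achiral), 4-hydroxy-2-methoxy-6-tridecylphenyl acetate | CCCCCCCCCCCCCc1cc(O)cc(OC)c1OC(C)=O | target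

**Total steps:** 4.
**Longest linear sequence:** 4 steps (1 → 3 → 5 → 6 → 8, i.e. Steps 1 → 2 → 3 → 4). From commercial 4 the sequence is 3 steps.

## Three steps most likely to fail
1. **Step 4 (proposed new step).** The product is an electron-rich hydroquinone monoacetate, so over-oxidation to the quinone is likely. Ortho-acetoxylation could also compete, because the para carbon is flanked by OMe and the alkyl chain.
   Fallback (known chemistry): oxidise 6 with Fremy's salt (Teuber oxidation, free para position) to 2-methoxy-6-tridecyl-1,4-benzoquinone, reduce with Na2S2O4, and treat with Ac2O/pyridine to give the diacetate. Then selectively cleave the unhindered acetate (K2CO3, MeOH, 0 °C) and keep the acetate flanked by OMe and tridecyl, giving 8.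
2. **Step 3.** Mono-demethylation is statistical, so the yield is about 50% with a risk of over-demethylation to the resorcinol.
   Fallback (different approach): couple tridecylMgBr with the MOM ether of 3-bromo-5-methoxyphenol under the Step 2 Kumada conditions, then remove the MOM group with HCl/MeOH to give 6. This avoids the symmetry problem.
3. **Step 2.** Ni-catalysed coupling of a primary alkyl Grignard with an electron-rich aryl bromide can give homocoupling or chain-isomerised products.
   Fallback: Wittig reaction of 3,5-dimethoxybenzaldehyde with dodecyltriphenylphosphonium bromide (n-BuLi, THF) to give the styrene ArCH=CH–C11H23, then H2, Pd/C, to give 5.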